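**Retrosynthetic overview**
- Late stage: the three acetates, the enone, the C11 oxygen (Rubottom-type oxidation of a ring enol ether) and the trans C2–C3 epoxide (from an anti-2,3-diol) are adjustments of one tricyclic core.
- Key disconnection: C1–C10 and C13–C14 are cut together, so the cyclohexene (ring A) and the ten-membered carbocycle (ring B) both come from an open-chain 2-ethoxydiene/isopropenyl ketone by a macrocyclising intramolecular Diels–Alder reaction; the diene is made in the same flask by Stille coupling of a C11 vinyl iodide.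
- The chain is built on the γ-lactone: C7–O by chelation-controlled reduction of an α-hydroxy enone, C6–C7 by acylation of a geometrically defined alkenyllithium with a Seebach dioxolanone, C8–C9 by a self-regenerating aldol, C8/C17 from (S)-malate.
- Ring order: γ-lactone first, then rings A and B in one operation, then the epoxide.

Convention and assumption (one line): locants C1–C20 are those of the target skeleton, called briarane here (C1–C10 ten-membered ring; C1, C10–C14 six-membered ring; C15 = CH3 on C1; C16 = CH2O on C5; C17/C18 = CH–CH3 of the lactone; C19 = lactone C=O; C20 = CH3 on C11); TBS = tert-butyldimethylsilyl; compounds 1, 3, 12, 13, 25 and 30 are bought.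

**Route**

Step 1
Reactants: 1 but-2-yn-1-ol
Product: 2 but-2-ynal
Conditions: MnO2 (10 equiv), CH2Cl2, rt; used as a dried solution
Reagents that add atoms: none
Why: Activated MnO2 oxidises the propargylic alcohol to the ynal (heterogeneous allylic/propargylic oxidation) without over-oxidation, and no stereocentre is involved.

Step 2
Reactants: 3 dimethyl (S)-malate
Product: 5 dimethyl (2S,3R)-3-methylmalate, via dilithium alkoxide enolate 4 (not isolated)
Conditions: LiN(iPr)2 (2.1 equiv), THF, −78 to −20 °C; MeI, −78 to 0 °C; AcOH quench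
Reagents that add atoms: iodomethane ([CH3]I)
Why: Fráter–Seebach alkylation, in which the chelated alkoxide–enolate dianion is methylated anti to the alkoxide and so sets C17 (3R, about 9:1) from the malate centre.

Step 3
Reactants: 5 dimethyl (2S,3R)-3-methylmalate
Product: 6 (2S,3R)-3-methylmalic acid
Conditions: KOH (2.5 equiv), MeOH/H2O, 0 °C to rt; HCl to pH 1, continuous extraction
Reagents that add atoms: potassium hydroxide ([K+].[OH-])
Why: Plain saponification of both methyl esters under mild conditions that do not epimerise the α-methyl carboxylate centre.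

Step 4
Reactants: 6 (2S,3R)-3-methylmalic acid
Product: 7 cis-dioxolanone acid
Conditions: pivalaldehyde (3 equiv), TsOH·H2O (5 mol%), H2SO4 (cat.), pentane, reflux, Dean–Stark; recrystallisation
Reagents that add atoms: pivalaldehyde (CC(C)(C)C=O)
Why: Seebach acetalisation of the α-hydroxy acid gives the five-membered dioxolanone as the thermodynamic cis isomer, so the new acetal centre (2S) stores the chirality of C8 for the next step (self-regeneration of stereocentres).

Step 5
Reactants: 7 cis-dioxolanone acid; 2 but-2-ynal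
Product: 11 silyloxyalkynyl dioxolanone acid, via dilithium ring enolate 8 (not isolated), via dilithium aldolate 9 (not isolated), via bis-silyl compound 10 (not isolated)
Conditions: LiN(SiMe3)2 (2.2 equiv), THF, −78 °C; 2 (1.3 equiv), −78 °C, 30 min; TBSOTf (2.4 equiv), −78 to −40 °C; aqueous citric acid work-up
Reagents that add atoms: tert-butyldimethylsilyl trifluoromethanesulfonate (CC(C)(C)[Si](C)(C)OS(=O)(=O)C(F)(F)F)
Why: Seebach self-regenerating aldol addition, in which the aldehyde attacks the enolate face anti to tert-butyl (C8 with net retention) through a closed Zimmerman–Traxler chair whose ring-locked enolate geometry puts O8 and the new O9 anti (C9 R), and the aldolate is silylated in situ to block retro-aldol.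

Step 6
Reactants: 12 [2-(1,3-dioxolan-2-yl)ethyl]magnesium bromide; 13 tert-butyldimethyl(prop-2-yn-1-yloxy)silane
Product: 16 (E)-alkenyl iodide acetal, via alkylcopper 14 (not isolated), via alkenylcopper 15 (not isolated)
Conditions: CuBr·SMe2 (1.05 equiv), THF, −40 °C; 13, −25 °C, 4 h; I2, −40 to 0 °C
Reagents that add atoms: iodine ([I][I])
Why: Normant syn-carbocupration in THF puts the alkyl group on the internal alkyne carbon and copper on the terminal carbon cis to it, and iodinolysis with retention fixes the trisubstituted alkene (iodine cis to the C4 chain, the later C5=C6 geometry).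

Step 7
Reactants: 16 (E)-alkenyl iodide acetal; 11 silyloxyalkynyl dioxolanone acid
Product: 19 α-hydroxy enone acid, via alkenyllithium 17 (not isolated), via lithium carboxylate 18 (not isolated)
Conditions: 16 (1.3 equiv), tBuLi (2.6 equiv), Et2O, −78 °C; 11 pretreated with LiN(SiMe3)2 (1.05 equiv), THF, −78 °C; mix, −78 °C, 1 h; AcOH then H2O, 0 °C
Reagents that add atoms: none
Why: Lithium–iodine exchange with retention followed by acylation of the alkenyllithium by the dioxolanone carbonyl, an activated ester whose tetrahedral adduct survives at −78 °C and collapses on work-up with loss of pivalaldehyde, gives the α-hydroxy enone without touching C8, C9 or C17.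

Step 8
Reactants: 19 α-hydroxy enone acid
Product: 21 alkynyl lactone acetal, via dihydroxy acid 20 (not isolated)
Conditions: Zn(BH4)2 (3 equiv), Et2O, −30 °C; aqueous NH4Cl; pyridinium p-toluenesulfonate (10 mol%), CH2Cl2, rt
Reagents that add atoms: none
Why: Chelation-controlled 1,2-reduction of the α-hydroxy enone (zinc bridges O7 and O8 and hydride enters from the CH(CH3)CO2 side, away from the silyloxy-bearing C9 arm) gives the 7,8-anti diol (C7 S), whose allylic hydroxyl then closes the γ-lactone on the C19 acid.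

Step 9
Reactants: 21 alkynyl lactone acetal
Product: 23 iodoalkenyl lactone acetal, via alkenylzirconocene 22 (not isolated)
Conditions: Cp2Zr(H)Cl (3.5 equiv), THF, rt to 40 °C; I2, 0 °C
Reagents that add atoms: iodine ([I][I])
Why: Schwartz hydrozirconation adds H–Zr syn and, after equilibration with excess reagent, places zirconium on the methyl-bearing carbon remote from the hindered C9, so iodinolysis with retention gives the (E)-iodide that carries the C10=C11 geometry of the future diene.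

Step 10
Reactants: 23 iodoalkenyl lactone acetal
Product: 24 iodoalkenyl lactone aldehyde
Conditions: pyridinium p-toluenesulfonate (0.3 equiv), acetone/H2O (10:1), 55 °C
Reagents that add atoms: water (O)
Why: Mild acid-catalysed acetal hydrolysis frees the C2 aldehyde while the silyl ethers, the lactone and the vinyl iodide are stable.

Step 11
Reactants: 24 iodoalkenyl lactone aldehyde; 25 isopropenylmagnesium bromide
Product: 27 aminoxy allylic alcohol, via α-aminoxy aldehyde 26 (not isolated)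
Conditions: nitrosobenzene (1.1 equiv), D-proline (20 mol%), CHCl3, 4 °C; then added to 25 (6 equiv), THF, −78 °C; H2O quench
Reagents that add atoms: nitrosobenzene (O=Nc1ccccc1)
Why: Proline-enamine α-aminoxylation (O-selective nitroso aldol) sets C3 (S) under catalyst control and the crude aldehyde is trapped by Grignard 1,2-addition, the configuration of the new C2 carbinol being irrelevant because it is oxidised in step 13.

Step 12
Reactants: 27 aminoxy allylic alcohol
Product: 28 allylic diol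
Conditions: Zn (10 equiv), AcOH/THF (1:4), rt
Reagents that add atoms: none
Why: Reductive N–O cleavage by zinc in acetic acid releases the C3 hydroxyl with retention, the vinyl iodide and the allylic lactone being inert to zinc at room temperature.

Step 13
Reactants: 28 allylic diol
Product: 29 α-hydroxy isopropenyl ketone
Conditions: MnO2 (20 equiv), CH2Cl2, rt
Reagents that add atoms: none
Why: MnO2 oxidises only the allylic C2 carbinol (chemoselective allylic oxidation), leaving the saturated C3 and tertiary C8 hydroxyls and giving the hydrogen-bond-activated dienophile.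

Step 14
Reactants: 29 α-hydroxy isopropenyl ketone; 30 tributyl(1-ethoxyethenyl)stannane
Product: 32 tricyclic enol ether hydroxy ketone, via ethoxydiene 31 (not isolated)
Conditions: Pd2(dba)3 (5 mol%), AsPh3 (20 mol%), CuI (10 mol%), DMF, 40 °C; then diluted into degassed toluene (0.5 mM), 2,6-di-tert-butyl-4-methylphenol (cat.), iPr2NEt (0.2 equiv), 120 °C, 36 h
Reagents that add atoms: none
Why: Proposed new method: a Stille coupling makes the electron-rich 2-ethoxydiene in situ and a macrocyclising intramolecular Diels–Alder reaction then forges C13–C14 and C1–C10, so that ring A and ring B close together with para regiochemistry (alkoxy-bearing C12 opposite the acyl-bearing C1), allylic 1,3-strain holding H9 in the diene plane so that the dienophile, delivered through C8, adds to that face of C10 while the exo-acyl mode usual for α-methyl enones gives the trans ring fusion (C1 S, C10 S), the closest known reactions being the macrocyclising intramolecular Diels–Alder closures of eleven-membered cytochalasan carbocycles and tandem Stille/Diels–Alder sequences.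

Step 15
Reactants: 32 tricyclic enol ether hydroxy ketone
Product: 33 tricyclic anti-diol
Conditions: Zn(BH4)2 (2 equiv), Et2O, −40 to −20 °C; aqueous potassium sodium tartrate work-up (pH 8)
Reagents that add atoms: none
Why: Chelation-controlled reduction of the α-hydroxy ketone (hydride anti to C4 on the zinc chelate) gives the 2,3-anti diol (C2 R) while the lactone and the enol ether are not reduced.

Step 16
Reactants: 33 tricyclic anti-diol
Product: 34 epoxy enol ether
Conditions: PPh3 (1.5 equiv), DIAD (1.5 equiv), toluene, 0 to 60 °C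
Reagents that add atoms: none
Why: Mitsunobu cyclodehydration of the anti-1,2-diol, in which the less hindered C3 hydroxyl is activated as the oxyphosphonium and displaced by the neopentyl C2 oxygen with inversion at C3, gives the trans (2R,3R) epoxide.

Step 17
Reactants: 34 epoxy enol ether
Product: 36 α-ketol, via ethoxy epoxide 35 (not isolated)
Conditions: dimethyldioxirane (1.05 equiv, acetone), CH2Cl2, −78 °C; pH 7 phosphate buffer, THF, 0 °C
Reagents that add atoms: dimethyldioxirane (CC1(C)OO1); water (O)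
Why: Rubottom-type oxidation, in which the enol ether (far more electron-rich than the C5=C6 alkene) is epoxidised from the α face opposite the axial C15 methyl and the C9 substituent and hydrolytic opening of the ethoxy epoxide gives the C12 ketone with the tertiary C11 hydroxyl (11S).

Step 18
Reactants: 36 α-ketol
Product: 37 cyclohexenone
Conditions: 2-iodoxybenzoic acid (IBX, 2.5 equiv), DMSO, 70 °C
Reagents that add atoms: none
Why: IBX dehydrogenation of the ketone can only run toward C13–C14 because C11 is quaternary, which gives the cyclohexenone without affecting any stereocentre.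

Step 19
Reactants: 37 cyclohexenone
Product: 38 tetraol
Conditions: Bu4NF (4 equiv), AcOH (4 equiv), THF, 0 °C to rt
Reagents that add atoms: none
Why: Buffered fluoride desilylation removes both silyl ethers (C9 and C16) while the acetic acid buffer protects the epoxide, the β-hydroxy lactone and the α-ketol from base.

Step 20
Reactants: 38 tetraol
Product: 39 CNP0226792.2
Conditions: Ac2O (6 equiv), Et3N (8 equiv), 4-(dimethylamino)pyridine (0.2 equiv), CH2Cl2, 0 to 35 °C
Reagents that add atoms: acetic anhydride (CC(=O)OC(C)=O)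
Why: Nucleophile-catalysed acetylation esterifies the primary C16, secondary C9 and tertiary α-ketol C11 hydroxyls, whereas the C8 hydroxyl, tertiary and flanked by three branched carbons, is expected to stay free.

**Compound list**

1 | but-2-yn-1-ol | CC#CCO | starting material
2 | but-2-ynal | CC#CC=O | intermediate
3 | dimethyl (S)-malate, dimethyl (2S)-2-hydroxybutanedioate | COC(=O)C[C@H](O)C(=O)OC | starting material
4 | dilithium alkoxide enolate of 3 | [Li+].[Li+].COC([O-])=C[C@H]([O-])C(=O)OC | intermediate (not isolated)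
5 | dimethyl (2S,3R)-3-methylmalate, dimethyl (2S,3R)-2-hydroxy-3-methylbutanedioate | COC(=O)[C@H](C)[C@H](O)C(=O)OC | intermediate
6 | (2S,3R)-3-methylmalic acid, (2S,3R)-2-hydroxy-3-methylbutanedioic acid | OC(=O)[C@H](C)[C@H](O)C(=O)O | intermediate
7 | cis-dioxolanone acid, (2R)-2-[(2S,4S)-2-tert-butyl-5-oxo-1,3-dioxolan-4-yl]propanoic acid | OC(=O)[C@H](C)[C@@H]1O[C@H](C(C)(C)C)OC1=O | intermediate
8 | dilithium ring enolate of 7 (carboxylate and dioxolanone enolate) | [Li+].[Li+].[O-]C(=O)[C@H](C)C1=C([O-])O[C@@H](C(C)(C)C)O1 | intermediate (not isolated)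
9 | dilithium aldolate, carboxylate and C9 alkoxide of (2R)-2-[(2S,4R)-2-tert-butyl-4-[(1R)-1-hydroxybut-2-yn-1-yl]-5-oxo-1,3-dioxolan-4-yl]propanoic acid | [Li+].[Li+].[O-]C(=O)[C@H](C)[C@]1([C@H]([O-])C#CC)O[C@H](C(C)(C)C)OC1=O | intermediate (not isolated)
10 | bis-silyl compound, TBS ester of 11 | CC(C)(C)[Si](C)(C)OC(=O)[C@H](C)[C@]1([C@H](O[Si](C)(C)C(C)(C)C)C#CC)O[C@H](C(C)(C)C)OC1=O | intermediate (not isolated)
11 | silyloxyalkynyl dioxolanone acid, (2R)-2-[(2S,4R)-2-tert-butyl-4-[(1R)-1-(TBS-oxy)but-2-yn-1-yl]-5-oxo-1,3-dioxolan-4-yl]propanoic acid | OC(=O)[C@H](C)[C@]1([C@H](O[Si](C)(C)C(C)(C)C)C#CC)O[C@H](C(C)(C)C)OC1=O | intermediate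
12 | [2-(1,3-dioxolan-2-yl)ethyl]magnesium bromide | Br[Mg]CCC1OCCO1 | starting material
13 | tert-butyldimethyl(prop-2-yn-1-yloxy)silane | C#CCO[Si](C)(C)C(C)(C)C | starting material
14 | alkylcopper, [2-(1,3-dioxolan-2-yl)ethyl]copper (MgBr2 complex) | [Cu]CCC1OCCO1 | intermediate (not isolated)
15 | alkenylcopper, [(1E)-2-(TBS-oxymethyl)-4-(1,3-dioxolan-2-yl)but-1-en-1-yl]copper | [Cu]/C=C(/CO[Si](C)(C)C(C)(C)C)CCC1OCCO1 | intermediate (not isolated)
16 | (E)-alkenyl iodide acetal, tert-butyl{[(2E)-4-(1,3-dioxolan-2-yl)-2-(iodomethylidene)butyl]oxy}dimethylsilane | I/C=C(/CO[Si](C)(C)C(C)(C)C)CCC1OCCO1 | intermediate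
17 | alkenyllithium, [(1E)-2-(TBS-oxymethyl)-4-(1,3-dioxolan-2-yl)but-1-en-1-yl]lithium | [Li]/C=C(/CO[Si](C)(C)C(C)(C)C)CCC1OCCO1 | intermediate (not isolated)
18 | lithium carboxylate of 11 | [Li+].[O-]C(=O)[C@H](C)[C@]1([C@H](O[Si](C)(C)C(C)(C)C)C#CC)O[C@H](C(C)(C)C)OC1=O | intermediate (not isolated)
19 | α-hydroxy enone acid, (2R,3R,5E)-3-[(1R)-1-(TBS-oxy)but-2-yn-1-yl]-6-(TBS-oxymethyl)-8-(1,3-dioxolan-2-yl)-3-hydroxy-2-methyl-4-oxooct-5-enoic acid | OC(=O)[C@H](C)[C@@](O)([C@H](O[Si](C)(C)C(C)(C)C)C#CC)C(=O)/C=C(/CO[Si](C)(C)C(C)(C)C)CCC1OCCO1 | intermediate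
20 | dihydroxy acid, (2R,3S,4S,5E)-3-[(1R)-1-(TBS-oxy)but-2-yn-1-yl]-6-(TBS-oxymethyl)-8-(1,3-dioxolan-2-yl)-3,4-dihydroxy-2-methyloct-5-enoic acid | OC(=O)[C@H](C)[C@@](O)([C@H](O[Si](C)(C)C(C)(C)C)C#CC)[C@@H](O)/C=C(/CO[Si](C)(C)C(C)(C)C)CCC1OCCO1 | intermediate (not isolated)
21 | alkynyl lactone acetal, (3R,4S,5S)-4-[(1R)-1-(TBS-oxy)but-2-yn-1-yl]-5-[(1E)-2-(TBS-oxymethyl)-4-(1,3-dioxolan-2-yl)but-1-en-1-yl]-4-hydroxy-3-methyloxolan-2-one | C[Si](C)(C(C)(C)C)OC/C(CCC1OCCO1)=C/[C@@H]2OC(=O)[C@H](C)[C@@]2(O)[C@H](O[Si](C)(C)C(C)(C)C)C#CC | intermediate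
22 | alkenylzirconocene, chlorobis(cyclopentadienyl)zirconium adduct of 21 (Zr on C11, H on C10, syn) | C[Si](C)(C(C)(C)C)OC/C(CCC1OCCO1)=C/[C@@H]2OC(=O)[C@H](C)[C@@]2(O)[C@H](O[Si](C)(C)C(C)(C)C)/C=C(/[Zr](Cl)(C1C=CC=C1)C1C=CC=C1)C | intermediate (not isolated)
23 | iodoalkenyl lactone acetal, (3R,4S,5S)-4-[(1R,2E)-1-(TBS-oxy)-3-iodobut-2-en-1-yl]-5-[(1E)-2-(TBS-oxymethyl)-4-(1,3-dioxolan-2-yl)but-1-en-1-yl]-4-hydroxy-3-methyloxolan-2-one | C[Si](C)(C(C)(C)C)OC/C(CCC1OCCO1)=C/[C@@H]2OC(=O)[C@H](C)[C@@]2(O)[C@H](O[Si](C)(C)C(C)(C)C)/C=C(/I)C | intermediate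
24 | iodoalkenyl lactone aldehyde, (3R,4S,5S)-4-[(1R,2E)-1-(TBS-oxy)-3-iodobut-2-en-1-yl]-5-[(1E)-2-(TBS-oxymethyl)-5-oxopent-1-en-1-yl]-4-hydroxy-3-methyloxolan-2-one | C[Si](C)(C(C)(C)C)OC/C(CCC=O)=C/[C@@H]1OC(=O)[C@H](C)[C@@]1(O)[C@H](O[Si](C)(C)C(C)(C)C)/C=C(/I)C | intermediate
25 | isopropenylmagnesium bromide (prop-1-en-2-ylmagnesium bromide) | CC(=C)[Mg]Br | starting material
26 | α-aminoxy aldehyde, as 24 but with 5-[(1E,4S)-2-(TBS-oxymethyl)-5-oxo-4-[(phenylamino)oxy]pent-1-en-1-yl] | C[Si](C)(C(C)(C)C)OC/C(C[C@H](ONc1ccccc1)C=O)=C/[C@@H]1OC(=O)[C@H](C)[C@@]1(O)[C@H](O[Si](C)(C)C(C)(C)C)/C=C(/I)C | intermediate (not isolated)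
27 | aminoxy allylic alcohol, as 24 but with 5-[(1E,4S)-2-(TBS-oxymethyl)-5-hydroxy-6-methyl-4-[(phenylamino)oxy]hepta-1,6-dien-1-yl] (both C2 epimers) | C[Si](C)(C(C)(C)C)OC/C(C[C@H](ONc1ccccc1)C(O)C(C)=C)=C/[C@@H]1OC(=O)[C@H](C)[C@@]1(O)[C@H](O[Si](C)(C)C(C)(C)C)/C=C(/I)C | intermediate
28 | allylic diol, as 24 but with 5-[(1E,4S)-2-(TBS-oxymethyl)-4,5-dihydroxy-6-methylhepta-1,6-dien-1-yl] (both C2 epimers) | C[Si](C)(C(C)(C)C)OC/C(C[C@H](O)C(O)C(C)=C)=C/[C@@H]1OC(=O)[C@H](C)[C@@]1(O)[C@H](O[Si](C)(C)C(C)(C)C)/C=C(/I)C | intermediate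
29 | α-hydroxy isopropenyl ketone, (3R,4S,5S)-4-[(1R,2E)-1-(TBS-oxy)-3-iodobut-2-en-1-yl]-5-[(1E,4S)-2-(TBS-oxymethyl)-4-hydroxy-6-methyl-5-oxohepta-1,6-dien-1-yl]-4-hydroxy-3-methyloxolan-2-one | C[Si](C)(C(C)(C)C)OC/C(C[C@H](O)C(=O)C(C)=C)=C/[C@@H]1OC(=O)[C@H](C)[C@@]1(O)[C@H](O[Si](C)(C)C(C)(C)C)/C=C(/I)C | intermediate
30 | tributyl(1-ethoxyethenyl)stannane | CCCC[Sn](CCCC)(CCCC)C(=C)OCC | starting material
31 | ethoxydiene, as 29 but with 4-[(1R,2E)-1-(TBS-oxy)-4-ethoxy-3-methylpenta-2,4-dien-1-yl] | C[Si](C)(C(C)(C)C)OC/C(C[C@H](O)C(=O)C(C)=C)=C/[C@@H]1OC(=O)[C@H](C)[C@@]1(O)[C@H](O[Si](C)(C)C(C)(C)C)/C=C(/C(=C)OCC)C | intermediate (not isolated)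
32 | tricyclic enol ether hydroxy ketone, (1S,3S,5E,7S,8S,9R,10S,17R)-9,16-bis(TBS-oxy)-12-ethoxy-3,8-dihydroxy-2-oxobriara-5,11-dien-19,7-olide | C[Si](C)(C(C)(C)C)OC/C1=C/[C@@H]2OC(=O)[C@H](C)[C@@]2(O)[C@H](O[Si](C)(C)C(C)(C)C)[C@@H]2[C@](C)(CCC(OCC)=C2C)C(=O)[C@@H](O)C1 | intermediate
33 | tricyclic anti-diol, (1S,2R,3S,5E,7S,8S,9R,10R,17R)-9,16-bis(TBS-oxy)-12-ethoxy-2,3,8-trihydroxybriara-5,11-dien-19,7-olide | C[Si](C)(C(C)(C)C)OC/C1=C/[C@@H]2OC(=O)[C@H](C)[C@@]2(O)[C@H](O[Si](C)(C)C(C)(C)C)[C@@H]2[C@](C)(CCC(OCC)=C2C)[C@@H](O)[C@@H](O)C1 | intermediate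
34 | epoxy enol ether, (1S,2R,3R,5E,7S,8S,9R,10R,17R)-9,16-bis(TBS-oxy)-2,3-epoxy-12-ethoxy-8-hydroxybriara-5,11-dien-19,7-olide | C[Si](C)(C(C)(C)C)OC/C1=C/[C@@H]2OC(=O)[C@H](C)[C@@]2(O)[C@H](O[Si](C)(C)C(C)(C)C)[C@@H]2[C@](C)(CCC(OCC)=C2C)[C@H]2O[C@@H]2C1 | intermediate
35 | ethoxy epoxide, (11S,12R)-11,12-epoxide of 34 with the oxirane on the α face | C[Si](C)(C(C)(C)C)OC/C1=C/[C@@H]2OC(=O)[C@H](C)[C@@]2(O)[C@H](O[Si](C)(C)C(C)(C)C)[C@@H]2[C@](C)(CC[C@@]3(OCC)O[C@@]23C)[C@H]2O[C@@H]2C1 | intermediate (not isolated)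
36 | α-ketol, (1S,2R,3R,5E,7S,8S,9R,10S,11S,17R)-9,16-bis(TBS-oxy)-2,3-epoxy-8,11-dihydroxy-12-oxobriar-5-en-19,7-olide | C[Si](C)(C(C)(C)C)OC/C1=C/[C@@H]2OC(=O)[C@H](C)[C@@]2(O)[C@H](O[Si](C)(C)C(C)(C)C)[C@@H]2[C@](C)(CCC(=O)[C@@]2(C)O)[C@H]2O[C@@H]2C1 | intermediate
37 | cyclohexenone, (1S,2R,3R,5E,7S,8S,9R,10S,11S,17R)-9,16-bis(TBS-oxy)-2,3-epoxy-8,11-dihydroxy-12-oxobriara-5,13-dien-19,7-olide | C[Si](C)(C(C)(C)C)OC/C1=C/[C@@H]2OC(=O)[C@H](C)[C@@]2(O)[C@H](O[Si](C)(C)C(C)(C)C)[C@@H]2[C@](C)(C=CC(=O)[C@@]2(C)O)[C@H]2O[C@@H]2C1 | intermediate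
38 | tetraol, (1S,2R,3R,5E,7S,8R,9R,10S,11S,17R)-2,3-epoxy-8,9,11,16-tetrahydroxy-12-oxobriara-5,13-dien-19,7-olide | OC/C1=C/[C@@H]2OC(=O)[C@H](C)[C@@]2(O)[C@H](O)[C@@H]2[C@](C)(C=CC(=O)[C@@]2(C)O)[C@H]2O[C@@H]2C1 | intermediate
39 | CNP0226792.2, (1S,2R,3R,5E,7S,8S,9R,10S,11S,17R)-9,11,16-triacetoxy-2,3-epoxy-8-hydroxy-12-oxobriara-5,13-dien-19,7-olide | CC(=O)OC/C1=C/[C@@H]2OC(=O)[C@H](C)[C@@]2(O)[C@H](OC(C)=O)[C@@H]2[C@](C)(C=CC(=O)[C@@]2(C)OC(C)=O)[C@H]2O[C@@H]2C1 | target

**Step count and risks**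

Total step count: 20. Longest linear sequence: 18 steps (steps 2–5 and 7–20, from 3).

The three steps most likely to fail:

- Step 14 (Stille/macrocyclising Diels–Alder cascade; a ten-membered ring closed by cycloaddition is unprecedented and the facial and exo selectivity rest on a model). The fallback sets out from 29 and replaces the open-chain cycloaddition by a templated one. The C3 and C8 hydroxyls are bridged with iPr2Si(OTf)2 and 2,6-lutidine under high dilution to give the cyclic diisopropylsilylene F1. Stille coupling with 30 and heating then let the Diels–Alder reaction run inside a nine-membered template that holds the dienophile on the C8 face, giving the bridged cycloadduct F2. Et3N·3HF cleaves the dialkoxysilane in preference to the two TBS ethers, and the route is rejoined at 32.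

- Step 8 (C7 configuration from chelation-controlled reduction next to a fully substituted carbinol). The fallback sets out from 19 and sets C7 by displacement instead of by hydride face selection. Reduction under non-chelating conditions (NaBH4, CeCl3·7H2O, MeOH, −78 °C) is expected to give mainly the C7-epimeric dihydroxy acid F3, which is kept as its carboxylate salt. Mitsunobu lactonisation (PPh3, DIAD, toluene, 0 °C) then displaces the activated allylic C7 hydroxyl by the C19 carboxylate with inversion, and the route is rejoined at 21.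

- Step 20 (acetylating the tertiary C11 hydroxyl while the tertiary C8 hydroxyl stays free). The fallback sets out from 34 and installs the C11 acetate directly. Pb(OAc)4 in benzene acetoxylates the enol ether at C11 to give the α-acetoxy ketone F4; the face selectivity of this step is not secured. IBX gives the enone acetate F5, and Bu4NF/AcOH gives the diol F6. Ac2O in pyridine without an acylation catalyst then esterifies only the C9 and C16 hydroxyls, arriving at 39.

Further compounds
F1 | step 14 | cyclic diisopropylsilylene of 29 (Si bridging O3 and O8) | C[Si](C)(C(C)(C)C)OC/C(C[C@H](O[Si]3(C(C)C)C(C)C)C(=O)C(C)=C)=C/[C@@H]1OC(=O)[C@H](C)[C@@]1(O3)[C@H](O[Si](C)(C)C(C)(C)C)/C=C(/I)C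
F2 | step 14 | bridged cycloadduct, O3,O8-diisopropylsilylene of 32 | C[Si](C)(C(C)(C)C)OC/C1=C/[C@@H]2OC(=O)[C@H](C)[C@@]2(O[Si]3(C(C)C)C(C)C)[C@H](O[Si](C)(C)C(C)(C)C)[C@@H]2[C@](C)(CCC(OCC)=C2C)C(=O)[C@@H](O3)C1
F3 | step 8 | C7-epimeric dihydroxy acid, (2R,3S,4R,5E)-3-[(1R)-1-(TBS-oxy)but-2-yn-1-yl]-6-(TBS-oxymethyl)-8-(1,3-dioxolan-2-yl)-3,4-dihydroxy-2-methyloct-5-enoic acid | OC(=O)[C@H](C)[C@@](O)([C@H](O[Si](C)(C)C(C)(C)C)C#CC)[C@H](O)/C=C(/CO[Si](C)(C)C(C)(C)C)CCC1OCCO1
F4 | step 20 | α-acetoxy ketone, 11-O-acetate of 36 | C[Si](C)(C(C)(C)C)OC/C1=C/[C@@H]2OC(=O)[C@H](C)[C@@]2(O)[C@H](O[Si](C)(C)C(C)(C)C)[C@@H]2[C@](C)(CCC(=O)[C@@]2(C)OC(C)=O)[C@H]2O[C@@H]2C1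
F5 | step 20 | enone acetate, 11-O-acetate of 37 | C[Si](C)(C(C)(C)C)OC/C1=C/[C@@H]2OC(=O)[C@H](C)[C@@]2(O)[C@H](O[Si](C)(C)C(C)(C)C)[C@@H]2[C@](C)(C=CC(=O)[C@@]2(C)OC(C)=O)[C@H]2O[C@@H]2C1
F6 | step 20 | 11-O-acetyl diol, 11-O-acetate of 38 | OC/C1=C/[C@@H]2OC(=O)[C@H](C)[C@@]2(O)[C@H](O)[C@@H]2[C@](C)(C=CC(=O)[C@@]2(C)OC(C)=O)[C@H]2O[C@@H]2C1
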